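## Retrosynthetic overview

1. Target 22 comes from acetylation of C13 alcohol 21, which comes from a photochemical singlet-oxygen ene reaction on α-methylene lactone 19 (makes C13–O, moves the olefin to C7=C11).
2. 19 comes from double epoxidation of the (1(10)Z,4E) macrocycle 17; the two oxirane rings are formed last.
3. 17 comes from chromium Barbier ring closure at C6–C7 of bromo enal 15 (ten-membered carbocycle first, then the γ-lactone).
4. 15 comes from aldehyde 11 (Baylis–Hillman, bromination); 11 comes from the electrochemical nickel-catalysed decarboxylative alkenylation that joins C9–C10 from Z-iodide 6 (geranyl acetate) and thioester acid 8.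
5. The only purchased stereocentre is C8, from (S)-2-acetoxysuccinic anhydride (L-malic acid); C6 and the four epoxide centres are set from it by substrate control.

Assumption: germacrane numbering is used (ring C1–C10, lactone carbons C11–C13, C14 on C10, C15 on C4); the SMILES is taken at face value, i.e. a cis 1,10-epoxide and a trans 4,5-epoxide; compounds 1, 4, 7 and 12 are taken as commercial.

## Route

Step 1
Reactants: 1 geranyl acetate
Product: 3 (2E)-3-methyl-6-oxohex-2-en-1-yl acetate, via ozonide 2 (not isolated)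
Conditions: O3 (1.0 equiv, Sudan Red 7B end-point), CH2Cl2, −78 °C; then Me2S, −78 °C → rt
Reagents that add atoms: ozone [O-][O+]=O
Why: Criegee ozonolysis with reductive work-up, in which the isolated electron-rich 6,7-olefin is cleaved much faster than the olefin deactivated by the allylic acetate; no stereocentre is formed and the E olefin (future C4=C5) is untouched.

Step 2
Reactants: 3 (2E)-3-methyl-6-oxohex-2-en-1-yl acetate; 4 ethyltriphenylphosphonium iodide
Product: 5 (2E,6Z)-7-iodo-3-methylocta-2,6-dien-1-yl acetate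
Conditions: 4, n-BuLi, THF, −78 → 0 °C; I2, −78 °C; NaN(SiMe3)2, −20 °C; then 3, −78 → −20 °C
Reagents that add atoms: iodine II
Why: Stork–Zhao-type Wittig olefination with the α-iodo ylide gives, under kinetic low-temperature control, the (Z)-2-iodoalk-2-ene (iodine cis to the chain), which fixes the future 1(10)Z geometry.

Step 3
Reactants: 5 (2E,6Z)-7-iodo-3-methylocta-2,6-dien-1-yl acetate
Product: 6 (2E,6Z)-7-iodo-3-methylocta-2,6-dien-1-ol
Conditions: K2CO3 (0.2 equiv), MeOH, rt
Reagents that add atoms: none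
Why: Base-catalysed transesterification (methanolysis) of the primary acetate; the vinyl iodide and both olefin geometries are inert.

Step 4
Reactants: 7 (S)-2-acetoxysuccinic anhydride
Product: 8 (3S)-3-acetoxy-4-(ethylsulfanyl)-4-oxobutanoic acid
Conditions: EtSH (1.5 equiv), pyridine (1.1 equiv), CH2Cl2, −20 → 0 °C
Reagents that add atoms: ethanethiol CCS
Why: Regioselective thiolysis (nucleophilic acyl substitution) of the anhydride at the more electrophilic carbonyl next to the acetoxy group gives the C7 thioester and the free distal acid; the purchased centre (future C8, S) is not touched, and the cold, weakly basic medium suppresses β-elimination of acetic acid.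

Step 5
Reactants: 8 (3S)-3-acetoxy-4-(ethylsulfanyl)-4-oxobutanoic acid; 6 (2E,6Z)-7-iodo-3-methylocta-2,6-dien-1-ol
Product: 10 S-ethyl (2S,4Z,8E)-2-acetoxy-10-hydroxy-4,8-dimethyldeca-4,8-dienethioate, via NHPI ester 9 (not isolated)
Conditions: 8 (2 equiv), N-hydroxyphthalimide, N,N'-diisopropylcarbodiimide, DMF, rt, 2 h; then 6, NiCl2·glyme (10 mol%), 2,2'-bipyridine (10 mol%), AgNO3 (0.3 equiv), LiCl, DMF, Mg anode, RVC cathode, constant current, rt
Reagents that add atoms: none
Why: Nickel-electrocatalytic decarboxylative alkenylation (reductive radical cross-coupling of a redox-active ester with an alkenyl iodide): cathodically generated low-valent nickel inserts into the C–I bond with retention of the Z geometry and captures the primary C9 radical released from the reduced ester, forming C9–C10 without touching C8.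

Step 6
Reactants: 10 S-ethyl (2S,4Z,8E)-2-acetoxy-10-hydroxy-4,8-dimethyldeca-4,8-dienethioate
Product: 11 (2S,4Z,8E)-2-acetoxy-10-hydroxy-4,8-dimethyldeca-4,8-dienal
Conditions: Et3SiH (3 equiv), 10% Pd/C (5 mol%), acetone, rt
Reagents that add atoms: none
Why: Fukuyama reduction of the thioester stops at the aldehyde under neutral conditions, so the α-acetoxy centre C8 is not epimerised and the acetate and trisubstituted olefins survive.

Step 7
Reactants: 11 (2S,4Z,8E)-2-acetoxy-10-hydroxy-4,8-dimethyldeca-4,8-dienal; 12 methyl acrylate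
Product: 13 methyl (3RS,4S,6Z,10E)-4-acetoxy-3,12-dihydroxy-6,10-dimethyl-2-methylidenedodeca-6,10-dienoate
Conditions: 12 (10 equiv), DABCO (0.5 equiv), MeOH (2 equiv), 0 °C → rt
Reagents that add atoms: none
Why: Morita–Baylis–Hillman reaction of the activated α-acetoxy aldehyde with the DABCO–acrylate zwitterion forms C7–C11; the new carbinol C7 is an epimer mixture, which does not matter because C7 becomes sp2 in step 9.

Step 8
Reactants: 13 methyl (3RS,4S,6Z,10E)-4-acetoxy-3,12-dihydroxy-6,10-dimethyl-2-methylidenedodeca-6,10-dienoate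
Product: 14 methyl (3RS,4S,6Z,10E)-4-acetoxy-3-hydroxy-6,10-dimethyl-2-methylidene-12-oxododeca-6,10-dienoate
Conditions: activated MnO2 (15 equiv), CH2Cl2, rt
Reagents that add atoms: none
Why: MnO2 allylic oxidation is selective for the electron-rich primary allylic alcohol (C6), giving the E-enal; the acrylate-deactivated secondary Baylis–Hillman alcohol is not oxidised.

Step 9
Reactants: 14 methyl (3RS,4S,6Z,10E)-4-acetoxy-3-hydroxy-6,10-dimethyl-2-methylidene-12-oxododeca-6,10-dienoate
Product: 15 methyl (2Z,4S,6Z,10E)-4-acetoxy-2-(bromomethyl)-6,10-dimethyl-12-oxododeca-2,6,10-trienoate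
Conditions: N-bromosuccinimide/Me2S (pre-mixed, 1.3 equiv), CH2Cl2, −20 → 0 °C
Reagents that add atoms: N-bromosuccinimide BrN1C(=O)CCC1=O
Why: Corey–Kim-type activation of the Baylis–Hillman alcohol followed by SN2′ attack of bromide at C13 gives the rearranged, thermodynamically favoured (2Z)-2-(bromomethyl)enoate; C8 is untouched.

Step 10
Reactants: 15 methyl (2Z,4S,6Z,10E)-4-acetoxy-2-(bromomethyl)-6,10-dimethyl-12-oxododeca-2,6,10-trienoate
Product: 17 (1(10)Z,4E,6R,7R,8S)-8-acetoxygermacra-1(10),4,11(13)-trien-12,6-olide, via hydroxy ester 16 (not isolated)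
Conditions: CrCl2 (10 equiv), THF, rt, syringe-pump addition of 15 (final 2 mM); aq. NH4Cl work-up; then p-TsOH·H2O (cat.), CH2Cl2, rt
Reagents that add atoms: none
Why: Intramolecular Nozaki–Hiyama (chromium Barbier) allylation at high dilution closes the ten-membered ring by γ-attack of the allylchromium on the enal through an anti-selective Zimmerman–Traxler chair (6,7-trans); C6 is set from C8 because the short tether delivers the aldehyde to the C9 face of the allyl unit while A(1,3) strain keeps H8 in the allyl plane and the acetate outside the ring, and acid then closes the trans-fused γ-lactone (C7 is only temporary).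

Step 11
Reactants: 17 (1(10)Z,4E,6R,7R,8S)-8-acetoxygermacra-1(10),4,11(13)-trien-12,6-olide
Product: 19 (1R,4R,5R,6S,7R,8S,10S)-8-acetoxy-1,10:4,5-diepoxygermacr-11(13)-en-12,6-olide, via 1,10-monoepoxide 18 (not isolated)
Conditions: dimethyldioxirane (2.4 equiv, ca. 0.07 M in acetone), CH2Cl2, −20 → 0 °C
Reagents that add atoms: dimethyldioxirane CC1(C)OO1
Why: Epoxidation by neutral oxygen transfer to the two electron-rich trisubstituted ring olefins (the acrylate is inert) from their exposed outer faces: at C4=C5, A(1,3) strain with C15 holds H6 in the olefin plane with the ring bond to C7 inside and O6 outside, giving the 5,6-threo 4R,5R-epoxide, and the 1(10)Z olefin is attacked on the face away from the inward-folded C8–C9 segment, giving the cis 1R,10S-epoxide.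

Step 12
Reactants: 19 (1R,4R,5R,6S,7R,8S,10S)-8-acetoxy-1,10:4,5-diepoxygermacr-11(13)-en-12,6-olide
Product: 21 (1R,4R,5R,6S,8S,10S)-8-acetoxy-1,10:4,5-diepoxy-13-hydroxygermacr-7(11)-en-12,6-olide, via 13-hydroperoxide 20 (not isolated)
Conditions: O2 (1 atm), meso-tetraphenylporphyrin (1 mol%), CDCl3 (filtered through K2CO3), 590 nm LEDs, 0 °C, 24–48 h; then PPh3 (1.2 equiv), 0 °C
Reagents that add atoms: oxygen O=O
Why: Proposed new method: a gem-directed Schenck ene photooxygenation of an α-methylene-γ-butyrolactone, in which sensitised singlet oxygen adds to the exocyclic C11=C13 bond and removes the pseudo-axial H7 (the allylic hydrogen geminal to the carbonyl) suprafacially, so that oxygen is delivered to C13 and the double bond moves to C7=C11, erasing the temporary C7 centre and leaving C6 and C8 untouched, after which PPh3 reduces the hydroperoxide; the closest known reaction type is the gem-selective ene photooxygenation of tiglates and related acyclic α,β-unsaturated esters, not yet shown for α-methylene lactones, which are sluggish towards singlet oxygen (hence the long-lifetime solvent and the prior conversion of both ring olefins into inert epoxides).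

Step 13
Reactants: 21 (1R,4R,5R,6S,8S,10S)-8-acetoxy-1,10:4,5-diepoxy-13-hydroxygermacr-7(11)-en-12,6-olide
Product: 22 (1R,4R,5R,6S,8S,10S)-8,13-diacetoxy-1,10:4,5-diepoxygermacr-7(11)-en-12,6-olide (CNP0271844.2)
Conditions: Ac2O, pyridine, DMAP (cat.), CH2Cl2, 0 °C
Reagents that add atoms: acetic anhydride CC(=O)OC(C)=O
Why: DMAP-catalysed acetylation of the primary allylic alcohol; no stereocentre is affected and the epoxides tolerate the buffered basic medium.

## Compound list

1 | geranyl acetate | CC(C)=CCC/C(C)=C/COC(C)=O | starting material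
2 | 3-[(3E)-5-acetoxy-3-methylpent-3-en-1-yl]-5,5-dimethyl-1,2,4-trioxolane (ozonide) | CC1(C)OOC(CC/C(C)=C/COC(C)=O)O1 | intermediate
3 | (2E)-3-methyl-6-oxohex-2-en-1-yl acetate | O=CCC/C(C)=C/COC(C)=O | intermediate
4 | ethyltriphenylphosphonium iodide | CC[P+](c1ccccc1)(c1ccccc1)c1ccccc1.[I-] | starting material
5 | (2E,6Z)-7-iodo-3-methylocta-2,6-dien-1-yl acetate | C/C(I)=C/CC/C(C)=C/COC(C)=O | intermediate
6 | (2E,6Z)-7-iodo-3-methylocta-2,6-dien-1-ol | C/C(I)=C/CC/C(C)=C/CO | intermediate
7 | (S)-2-acetoxysuccinic anhydride | CC(=O)O[C@H]1CC(=O)OC1=O | starting material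
8 | (3S)-3-acetoxy-4-(ethylsulfanyl)-4-oxobutanoic acid | CCSC(=O)[C@@H](OC(C)=O)CC(O)=O | intermediate
9 | 1,3-dioxoisoindolin-2-yl (3S)-3-acetoxy-4-(ethylsulfanyl)-4-oxobutanoate (NHPI ester) | CCSC(=O)[C@@H](OC(C)=O)CC(=O)ON1C(=O)c2ccccc2C1=O | intermediate
10 | S-ethyl (2S,4Z,8E)-2-acetoxy-10-hydroxy-4,8-dimethyldeca-4,8-dienethioate | CCSC(=O)[C@@H](OC(C)=O)C/C(C)=C\CC/C(C)=C/CO | intermediate
11 | (2S,4Z,8E)-2-acetoxy-10-hydroxy-4,8-dimethyldeca-4,8-dienal | O=C[C@@H](OC(C)=O)C/C(C)=C\CC/C(C)=C/CO | intermediate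
12 | methyl acrylate | C=CC(=O)OC | starting material
13 | methyl (3RS,4S,6Z,10E)-4-acetoxy-3,12-dihydroxy-6,10-dimethyl-2-methylidenedodeca-6,10-dienoate | C=C(C(=O)OC)C(O)[C@@H](OC(C)=O)C/C(C)=C\CC/C(C)=C/CO | intermediate
14 | methyl (3RS,4S,6Z,10E)-4-acetoxy-3-hydroxy-6,10-dimethyl-2-methylidene-12-oxododeca-6,10-dienoate | C=C(C(=O)OC)C(O)[C@@H](OC(C)=O)C/C(C)=C\CC/C(C)=C/C=O | intermediate
15 | methyl (2Z,4S,6Z,10E)-4-acetoxy-2-(bromomethyl)-6,10-dimethyl-12-oxododeca-2,6,10-trienoate | BrC/C(C(=O)OC)=C\[C@@H](OC(C)=O)C/C(C)=C\CC/C(C)=C/C=O | intermediate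
16 | methyl (1(10)Z,4E,6R,7S,8S)-8-acetoxy-6-hydroxygermacra-1(10),4,11(13)-trien-12-oate (hydroxy ester) | C=C(C(=O)OC)[C@H]1[C@H](O)/C=C(\C)CC/C=C(/C)C[C@@H]1OC(C)=O | intermediate
17 | (1(10)Z,4E,6R,7R,8S)-8-acetoxygermacra-1(10),4,11(13)-trien-12,6-olide | C=C1C(=O)O[C@@H]2/C=C(\C)CC/C=C(/C)C[C@H](OC(C)=O)[C@@H]12 | intermediate
18 | (1R,4E,6R,7R,8S,10S)-8-acetoxy-1,10-epoxygermacra-4,11(13)-dien-12,6-olide | C=C1C(=O)O[C@@H]2/C=C(\C)CC[C@H]3O[C@@]3(C)C[C@H](OC(C)=O)[C@@H]12 | intermediate
19 | (1R,4R,5R,6S,7R,8S,10S)-8-acetoxy-1,10:4,5-diepoxygermacr-11(13)-en-12,6-olide | C=C1C(=O)O[C@@H]2[C@H]3O[C@]3(C)CC[C@H]3O[C@@]3(C)C[C@H](OC(C)=O)[C@@H]12 | intermediate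
20 | (1R,4R,5R,6S,8S,10S)-8-acetoxy-1,10:4,5-diepoxy-13-hydroperoxygermacr-7(11)-en-12,6-olide | OOCC1=C2[C@@H](OC(C)=O)C[C@]3(C)O[C@@H]3CC[C@@]3(C)O[C@@H]3[C@H]2OC1=O | intermediate
21 | (1R,4R,5R,6S,8S,10S)-8-acetoxy-1,10:4,5-diepoxy-13-hydroxygermacr-7(11)-en-12,6-olide | OCC1=C2[C@@H](OC(C)=O)C[C@]3(C)O[C@@H]3CC[C@@]3(C)O[C@@H]3[C@H]2OC1=O | intermediate
22 | (1R,4R,5R,6S,8S,10S)-8,13-diacetoxy-1,10:4,5-diepoxygermacr-7(11)-en-12,6-olide (CNP0271844.2) | CC(=O)OCC1=C2[C@@H](OC(C)=O)C[C@]3(C)O[C@@H]3CC[C@@]3(C)O[C@@H]3[C@H]2OC1=O | target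

## Step count and risks

Total steps: 13. Longest linear sequence: 12 steps (1–3, then 5–13).

Three steps most likely to fail:

Step 10 (ring closure). Oligomerisation, 1,4-elimination of the C8 acetate from the allylchromium, or the wrong C6 epimer are all possible. The fallback leaves the organochromium/bromide manifold: set out from 14, acetylate the Baylis–Hillman alcohol (Ac2O, pyridine, DMAP) to methyl (3RS,4S,6Z,10E)-3,4-diacetoxy-6,10-dimethyl-2-methylidene-12-oxododeca-6,10-dienoate F1, and close the ring by palladium-catalysed umpolung allylation (Pd(PPh3)4, Et2Zn, THF, high dilution). Zerovalent palladium ionises the allylic acetate, ethyl transfer from zinc gives a nucleophilic allylzinc, and this adds to the enal through the same type of chair; the zinc alkoxide gives hydroxy ester 16 on work-up, acid lactonises it as before, and the route is rejoined at 17.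

Step 11 (facial selectivity of two epoxidations on a flexible ring). The fallback replaces conformational control at C4=C5 by hydroxyl direction: set out from 15, run the chromium cyclisation without the acid treatment and isolate 16. Then epoxidise the allylic alcohol with VO(acac)2 (cat.) and t-BuOOH in CH2Cl2; the metal alkoxide delivers oxygen syn to the C6 hydroxyl in the A(1,3)-minimised conformer (threo), giving methyl (1(10)Z,4R,5R,6S,7S,8S)-8-acetoxy-4,5-epoxy-6-hydroxygermacra-1(10),11(13)-dien-12-oate F2. Lactonise under non-acidic conditions (DBU cat., toluene, 40 °C) to (1(10)Z,4R,5R,6S,7R,8S)-8-acetoxy-4,5-epoxygermacra-1(10),11(13)-dien-12,6-olide F3. Only the 1(10) olefin is then left for dimethyldioxirane (1.2 equiv), and the route is rejoined at 19.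

Step 12 (proposed new step; the acrylate-type olefin may be too electron-poor for singlet oxygen, or the geometry for H7 abstraction may be poor). The fallback uses known chemistry only: set out from 19 and add bromine across the exocyclic olefin (Br2, CH2Cl2, 0 °C, dark, propylene oxide as acid scavenger) to give the 11,13-dibromide of 19, (1R,4R,5R,6S,8S,10S)-8-acetoxy-11,13-dibromo-1,10:4,5-diepoxygermacran-12,6-olide F4. Dehydrobrominate with DBU (H7/Br11 elimination to the conjugated endocyclic olefin) to (1R,4R,5R,6S,8S,10S)-8-acetoxy-13-bromo-1,10:4,5-diepoxygermacr-7(11)-en-12,6-olide F5. Displace the allylic bromide with KOAc/18-crown-6 in MeCN; this gives 22 directly, so the fallback rejoins at the target.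

Further compounds
F1 | step 10 | methyl (3RS,4S,6Z,10E)-3,4-diacetoxy-6,10-dimethyl-2-methylidene-12-oxododeca-6,10-dienoate | C=C(C(=O)OC)C(OC(C)=O)[C@@H](OC(C)=O)C/C(C)=C\CC/C(C)=C/C=O
F2 | step 11 | methyl (1(10)Z,4R,5R,6S,7S,8S)-8-acetoxy-4,5-epoxy-6-hydroxygermacra-1(10),11(13)-dien-12-oate | C=C(C(=O)OC)[C@H]1[C@H](O)[C@H]2O[C@]2(C)CC/C=C(/C)C[C@@H]1OC(C)=O
F3 | step 11 | (1(10)Z,4R,5R,6S,7R,8S)-8-acetoxy-4,5-epoxygermacra-1(10),11(13)-dien-12,6-olide | C=C1C(=O)O[C@@H]2[C@H]3O[C@]3(C)CC/C=C(/C)C[C@H](OC(C)=O)[C@@H]12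
F4 | step 12 | (1R,4R,5R,6S,8S,10S)-8-acetoxy-11,13-dibromo-1,10:4,5-diepoxygermacran-12,6-olide (C11 epimers) | BrCC1(Br)C(=O)O[C@@H]2[C@H]3O[C@]3(C)CC[C@H]3O[C@@]3(C)C[C@H](OC(C)=O)[C@@H]12
F5 | step 12 | (1R,4R,5R,6S,8S,10S)-8-acetoxy-13-bromo-1,10:4,5-diepoxygermacr-7(11)-en-12,6-olide | BrCC1=C2[C@@H](OC(C)=O)C[C@]3(C)O[C@@H]3CC[C@@]3(C)O[C@@H]3[C@H]2OC1=O
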